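## Analysis of the target

The target is a flavone: a benzo ring A fused to a 4-pyranone ring C that carries the phenyl ring B at C2. Ring A bears a methoxy group at C5, a hydroxyl at C7 and, between them at C6, an N-methylpiperidin-2-yl group. The only stereocentre is C2 of the piperidine, and it is S (N > aryl carbon > ring CH2 > H). It is benzylic, lies between two oxygen-bearing carbons, and has no neighbouring stereocentre to relay from, so it must be set by a reagent or catalyst.

The sensitive elements are:
- the chromone enone, which accepts nucleophiles and can be hydrogenated at C2=C3;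
- the benzylic C–N bond next to a free ortho-phenol, which can ionise towards a quinone methide and racemise C2;
- the basic tertiary amine.

The synthesis is hard for two reasons. Ring A is substituted at five of its six carbons, and O5 must end as the methyl ether while O7 ends free, which is the reverse of the usual ease of alkylation in 5,7-dioxygenated chromones.

The strategy rests on one feature: C4a (carrying the C4 acyl carbon) and C8a (carrying O1) are adjacent ring-A carbons, and C5 next to C4a carries oxygen. An aryne across C4a≡C8a is therefore polarised by the C5 alkoxy group so that an oxygen nucleophile enters at C8a and carbon at C4a.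

## Retrosynthetic reasoning

**C7–O benzyl bond (24 from 23).** The free 7-hydroxyl is unmasked last by hydrogenolysis. A free phenol ortho to the benzylic amine is the arrangement most prone to racemisation and to attack by one-carbon electrophiles, so it should exist only in the final compound.

**N–CH3 bond (23 from 21 through 22).** The methyl group on nitrogen is added by reductive methylation of the secondary amine 22, which is released from carbamate 21. The carbamate is needed up to this point: it keeps nitrogen from adding to the aryne, from being alkylated in the O-methylation and from binding Lewis acids.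

**O5–CH3 bond (21 from 20, and 20 from 19).** O5 and O7 are both benzyl ethers in 19. They are told apart by position: only O5 sits peri to the C4 carbonyl and can form a six-membered chelate with a Lewis acid, so only that ether is cleaved. Methylation of the freed 5-hydroxyl then gives 21. Identical ethers are accepted at this point because they make the earlier ring-A chemistry symmetric.

**O1–C2 bond of ring C (19 from 17).** The pyranone is opened to the ortho-hydroxyaryl ynone 17. The forward step is a conjugate closure of the C8a oxygen onto the alkyne carbon that carries the phenyl ring. It must run in the six-membered mode and not give the five-membered aurone.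

**C4a–C4 and C8a–O1 bonds (17 from 14 and 15 through aryne 16).** Both bonds that attach the three-carbon unit and the ring oxygen to ring A are cut at once. The acyl carbon and the oxygen come from one molecule of acid 15, and ring A comes from aryne 16, which is released from silyl triflate 14 by fluoride.
- Why here: the cut removes the whole C2–C3–C4–O1 unit with ring B in one operation and leaves a ring-A piece that derives from a symmetric phenol.
- Why not a direct acylation of phenol 10: that would need acidic conditions, which neither the carbamate nor an ynone tolerates.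
- What the forward step must achieve: oxygen must add at C8a only, and the aryl anion must then be acylated rather than protonated.

**C–Si and O–S bonds (14 from 10 through 11, 12 and 13).** The silyl triflate comes from phenol 10 by ortho-bromination, O-silylation, bromine–lithium exchange with 1,3-migration of silicon from oxygen to carbon, and triflation. The two positions ortho to the hydroxyl of 10 are interchanged by rotation about the aryl–piperidine bond, so bromination can give only one monobromide.

**C2–H bond at the stereocentre (10 from 7 through 8 and 9).** The stereocentre is made by enantioselective hydrogenation of the cyclic imine 7, followed by N-protection and desilylation. This places the asymmetric step early, on a small substrate with no reducible group besides the C=N bond.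

**Aryl–C2 and N=C2 bonds (7 from 2 and 3 through 4, 5 and 6; 2 from 1).** The imine comes from the amino ketone released from 5. Ketone 5 comes from addition of aryllithium 4 to the N-acyl lactam 3, and 4 from deprotonation of 2 at the carbon between the two benzyloxy groups. A benzoic acid-based entry to this aryl unit was set aside: converting a carboxyl group into the phenol costs several steps, and a Dakin-type oxidation is unfavourable when the alkoxy groups are meta to the formyl group. Phenol 1 already has the 1,3,5-oxygen pattern.

## Alternatives that were turned down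

**Alternative 1:** The N–C2 bond of the piperidine is disconnected on a finished flavone.
- Forward key step: a chiral Brønsted acid dehydrates the racemic hydroxy carbamate A2 to the ortho-quinone methide A3. The carbamate nitrogen then adds to the methide carbon (6-exo-trig) to give A1.
- For: both enantiomers of A2 pass through planar A3, so the step is stereoconvergent. The stereocentre is set late, and O5 and O7 are already differentiated. On these points it is stronger than the chosen route.
- Against: A3 is also the species through which A1 can re-ionise, so the enantiomeric purity depends on a kinetic preference that the acid can erode. The 7-hydroxyl is a vinylogous acid conjugated to the chromone carbonyl, so it pushes electrons poorly and ionisation needs forcing. Carbamate nitrogen is a weak nucleophile for this type of catalysis. Making A2 requires acylation of a 5,7-dioxygenated flavone at C6 in competition with C8.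
- Comparison: the chosen route sets C2 early on a simple imine and keeps nitrogen as a carbamate, with no free ortho-phenol, until the last step. It is longer but does not depend on a reversible stereo-defining step.

**Alternative 2:** The C6–C(pyridyl) and C7–O bonds are disconnected together.
- Forward key step: fluoride generates the flavone aryne A5. It undergoes (3+2) cycloaddition with pyridine N-oxide A6, and N–O cleavage gives A4.
- For: two ring-A bonds are made in one step. The C5 methoxy group directs oxygen to the distal C7 and carbon to C6, which is the correct sense. O7 arrives free and O5 already methylated, so no ether differentiation is needed. On step count and on the O5/O7 problem it is stronger than the chosen route.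
- Against: the stereocentre is still absent in A4. It would have to come from enantioselective reduction of a 2-arylpyridinium ring whose aryl group is di-ortho-substituted, next to a reducible chromone C2=C3 bond and a free phenol. Cycloadducts of N-oxides and arynes can also rearrange to the 3-pyridyl isomer. The aryne sits on an electrophilic chromone that fluoride and other nucleophiles can attack.
- Comparison: the chosen route also uses an aryne, but for heteroatom and acyl transfer on an electron-rich ring, and it does the asymmetric reduction on a substrate without competing reducible groups.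

**Alternative 3:** Ring A is disconnected at four bonds (C8a–C8, C7–C8, C5–C6, C4a–C5) into the pyranonyl diazoketone A8 and the siloxyalkyne A9.
- Forward key step: blue light induces Wolff rearrangement of A8 to a vinylketene. This adds A9 in a (2+2) sense, the cyclobutenone opens, and six-electron closure gives phenol A7.
- For: it is the most convergent plan. The stereocentre in A9 comes from the chiral pool, so no asymmetric step is needed. A7 has O5 free and O7 silylated, so the differentiation that costs the chosen route three steps is built in. On these points it is clearly stronger.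
- Against: A9 requires ynolate chemistry with strong base next to an N-acylated stereocentre, with a risk of epimerisation, and siloxyalkynes are labile. A8 requires diazo chemistry on a pyranone that is itself photoactive and a Michael acceptor. The bulky branched substituent must end up between two oxygens in the pericyclic cascade. Both fragments take several steps, so the total is not shorter.
- Comparison: the chosen route buys ring A with its oxygen pattern rather than building it, and its key step starts from a bench-stable silyl triflate. The price is the late ether differentiation.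

Key step: step 9

Remark: the sense of induction of the iridium catalyst on this hindered imine cannot be predicted with confidence. The ligand enantiomer that gives the S amine is assumed to be identified in a trial run, and the route is written for it.

## Route

Step 1
Reactants: 1 3,5-bis(benzyloxy)phenol
Product: 2 [3,5-bis(benzyloxy)phenoxy]tri(propan-2-yl)silane
Conditions: i-Pr3SiCl, imidazole, DMF, rt
Reagents that add atoms: chlorotri(propan-2-yl)silane, CC(C)[Si](Cl)(C(C)C)C(C)C
Why: O-silylation of a phenol; the bulky silyl ether does not direct lithiation, shields its own ortho positions, and withstands n-BuLi and the later acid step.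

Step 2
Reactants: 2 [3,5-bis(benzyloxy)phenoxy]tri(propan-2-yl)silane; 3 tert-butyl 2-oxopiperidine-1-carboxylate
Product: 5 tert-butyl (5-{2,6-bis(benzyloxy)-4-[tri(propan-2-yl)silyloxy]phenyl}-5-oxopentyl)carbamate, via aryllithium 4 (not isolated)
Conditions: n-BuLi, THF, 0 °C; then 3, −78 °C to −20 °C; aq. NH4Cl
Reagents that add atoms: none
Why: directed ortho-metalation occurs at the carbon flanked by both benzyloxy groups, where two ether oxygens cooperate. The aryllithium then adds to the activated lactam carbonyl of 3, which opens to the N-Boc amino ketone and is too hindered for a second addition.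

Step 3
Reactants: 5 tert-butyl (5-{2,6-bis(benzyloxy)-4-[tri(propan-2-yl)silyloxy]phenyl}-5-oxopentyl)carbamate
Product: 7 6-{2,6-bis(benzyloxy)-4-[tri(propan-2-yl)silyloxy]phenyl}-2,3,4,5-tetrahydropyridine, via amino ketone 6 (not isolated)
Conditions: CF3CO2H, CH2Cl2, 0 °C to rt; aq. NaHCO3; then toluene, 4 Å molecular sieves, 60 °C
Reagents that add atoms: none
Why: acidolysis of the Boc group, then intramolecular condensation of the primary amine with the aryl ketone to the six-membered cyclic imine. Warming over sieves compensates for the hindered carbonyl; the benzyl and silyl ethers are stable to this acid.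

Step 4
Reactants: 7 6-{2,6-bis(benzyloxy)-4-[tri(propan-2-yl)silyloxy]phenyl}-2,3,4,5-tetrahydropyridine
Product: 8 (S)-2-{2,6-bis(benzyloxy)-4-[tri(propan-2-yl)silyloxy]phenyl}piperidine
Conditions: H2 (50 bar), [Ir(cod)Cl]2 (1 mol%), f-Binaphane (2.2 mol%, enantiomer giving S), I2 (5 mol%), CH2Cl2, rt
Reagents that add atoms: none
Why: iridium–diphosphine catalysed asymmetric hydrogenation of a 2-aryl cyclic imine. The chiral ligand decides the face of hydride delivery to C=N and so sets C2 as S, helped by the large size difference between the twisted di-ortho-substituted aryl group and the ring CH2. Benzyl ethers are not cleaved by the homogeneous catalyst.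

Step 5
Reactants: 8 (S)-2-{2,6-bis(benzyloxy)-4-[tri(propan-2-yl)silyloxy]phenyl}piperidine
Product: 9 tert-butyl (S)-2-{2,6-bis(benzyloxy)-4-[tri(propan-2-yl)silyloxy]phenyl}piperidine-1-carboxylate
Conditions: Boc2O, Et3N, CH2Cl2, rt to 40 °C
Reagents that add atoms: di-tert-butyl dicarbonate, CC(C)(C)OC(=O)OC(=O)OC(C)(C)C
Why: carbamate formation on the secondary amine. Boc is chosen because it survives brief n-BuLi at low temperature, fluoride and the aryne step, and removes the nucleophilicity of nitrogen.

Step 6
Reactants: 9 tert-butyl (S)-2-{2,6-bis(benzyloxy)-4-[tri(propan-2-yl)silyloxy]phenyl}piperidine-1-carboxylate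
Product: 10 tert-butyl (S)-2-[2,6-bis(benzyloxy)-4-hydroxyphenyl]piperidine-1-carboxylate
Conditions: Bu4NF, AcOH, THF, 0 °C
Reagents that add atoms: none
Why: fluoride cleavage of the aryl silyl ether. The acetic acid buffer avoids a free phenoxide para to the benzylic carbamate.

Step 7
Reactants: 10 tert-butyl (S)-2-[2,6-bis(benzyloxy)-4-hydroxyphenyl]piperidine-1-carboxylate
Product: 11 tert-butyl (S)-2-[2,6-bis(benzyloxy)-3-bromo-4-hydroxyphenyl]piperidine-1-carboxylate
Conditions: NBS (1.0 equiv), CH2Cl2, −78 °C to 0 °C, dark
Reagents that add atoms: N-bromosuccinimide, O=C1CCC(=O)N1Br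
Why: electrophilic aromatic bromination ortho to the free phenol. The two ortho carbons are equivalent through aryl rotation and the para carbon is blocked, so one monobromide results; one equivalent at low temperature limits dibromination.

Step 8
Reactants: 11 tert-butyl (S)-2-[2,6-bis(benzyloxy)-3-bromo-4-hydroxyphenyl]piperidine-1-carboxylate
Product: 14 tert-butyl (S)-2-[2,6-bis(benzyloxy)-3-(trimethylsilyl)-4-(trifluoromethylsulfonyloxy)phenyl]piperidine-1-carboxylate, via trimethylsilyl ether 12 (not isolated), via lithium silylphenoxide 13 (not isolated)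
Conditions: (Me3Si)2NH, THF, 65 °C, evaporate; n-BuLi, THF, −100 °C to −78 °C; Tf2O, −78 °C to 0 °C
Reagents that add atoms: hexamethyldisilazane, C[Si](C)(C)N[Si](C)(C)C; trifluoromethanesulfonic anhydride, O=S(=O)(OS(=O)(=O)C(F)(F)F)C(F)(F)F
Why: standard one-flask sequence from an ortho-bromophenol: O-silylation, bromine–lithium exchange, retro-Brook 1,3-migration of silicon from oxygen to carbon, and triflation of the phenoxide. The exchange is far faster at this temperature than attack on the carbamate or deprotonation at the benzylic C–H, which the two ortho substituents hold in the aryl plane.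

Step 9
Reactants: 14 tert-butyl (S)-2-[2,6-bis(benzyloxy)-3-(trimethylsilyl)-4-(trifluoromethylsulfonyloxy)phenyl]piperidine-1-carboxylate; 15 3-phenylprop-2-ynoic acid
Product: 17 tert-butyl (S)-2-[2,6-bis(benzyloxy)-4-hydroxy-3-(3-phenylprop-2-ynoyl)phenyl]piperidine-1-carboxylate, via aryne 16 (not isolated)
Conditions: 15 (2 equiv), CsF (4 equiv), THF, sealed tube, 100 °C
Reagents that add atoms: none
Why: Fluoride attacks the trimethylsilyl group of 14 and triflate leaves, giving aryne 16 with its strained bond between the carbons that become C4a and C8a. The carboxylate of 15 adds through oxygen at C8a, because the benzyloxy group on the neighbouring C5 withdraws inductively, distorts the aryne so that the distal carbon is the electrophilic one, and stabilises the aryl anion that develops at C4a; C8a is also the less hindered end, with only the C8–H beside it. The C4a carbanion of the resulting aryl ester attacks its own ester carbonyl through a four-membered cyclic alkoxide, which opens by C–O cleavage to the ortho-acyl phenoxide, so the aryne is inserted into the C–O bond of the acid, forming C8a–O1 and C4a–C4. The closest known reaction type is the fluoride-induced insertion of arynes into carboxylic acids that gives ortho-hydroxyaryl ketones. No ring is retained (the four-membered ring is transient) and no stereocentre is made; the piperidine C2 is remote from the reacting carbons and carries a non-nucleophilic carbamate, so it is untouched and nitrogen does not add to the aryne. Two selectivities are needed: oxygen at C8a rather than C4a, secured by the C5 alkoxy group as described, and acyl transfer rather than protonation of the aryl anion or its closure onto the alkyne, favoured by an ether solvent with sparingly soluble CsF (few proton donors, slow aryne release) and by the short tether to the carbonyl. Any 19 formed at this stage by six-membered closure of the phenoxide is carried on with 17.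

Step 10
Reactants: 17 tert-butyl (S)-2-[2,6-bis(benzyloxy)-4-hydroxy-3-(3-phenylprop-2-ynoyl)phenyl]piperidine-1-carboxylate
Product: 19 tert-butyl (S)-2-[5,7-bis(benzyloxy)-4-oxo-2-phenyl-4H-chromen-6-yl]piperidine-1-carboxylate, via enaminone 18 (not isolated)
Conditions: Et2NH, EtOH, rt to 60 °C
Reagents that add atoms: none
Why: conjugate addition of the secondary amine to the ynone gives a β-amino enone. The phenol then adds at the same β-carbon and the amine is expelled (addition–elimination), so ring C closes in the 6-endo sense and the 5-exo aurone pathway of simple base treatment is avoided.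

Step 11
Reactants: 19 tert-butyl (S)-2-[5,7-bis(benzyloxy)-4-oxo-2-phenyl-4H-chromen-6-yl]piperidine-1-carboxylate
Product: 20 tert-butyl (S)-2-[7-(benzyloxy)-5-hydroxy-4-oxo-2-phenyl-4H-chromen-6-yl]piperidine-1-carboxylate
Conditions: MgBr2·OEt2 (3 equiv), toluene–Et2O, rt to 60 °C; cold 0.5 M HCl
Reagents that add atoms: none
Why: chelation-controlled ether cleavage. Divalent magnesium bridges the C4 carbonyl oxygen and O5, and bromide removes the benzyl group from that oxygen only, since the C7 ether cannot chelate; this mild Lewis acid is expected to leave the carbamate intact.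

Step 12
Reactants: 20 tert-butyl (S)-2-[7-(benzyloxy)-5-hydroxy-4-oxo-2-phenyl-4H-chromen-6-yl]piperidine-1-carboxylate
Product: 21 tert-butyl (S)-2-[7-(benzyloxy)-5-methoxy-4-oxo-2-phenyl-4H-chromen-6-yl]piperidine-1-carboxylate
Conditions: MeI, K2CO3, DMF, 40 °C
Reagents that add atoms: iodomethane, CI
Why: Williamson O-methylation. The hydrogen-bonded 5-hydroxyl needs a polar aprotic solvent and warming, and the fully substituted carbamate nitrogen offers no competing site.

Step 13
Reactants: 21 tert-butyl (S)-2-[7-(benzyloxy)-5-methoxy-4-oxo-2-phenyl-4H-chromen-6-yl]piperidine-1-carboxylate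
Product: 23 (S)-7-(benzyloxy)-5-methoxy-6-(1-methylpiperidin-2-yl)-2-phenyl-4H-chromen-4-one, via secondary amine 22 (not isolated)
Conditions: 4 M HCl in dioxane, 0 °C to rt, evaporate; Et3N, aq. CH2O, NaBH(OAc)3, ClCH2CH2Cl, rt
Reagents that add atoms: formaldehyde, C=O
Why: acidolysis of the Boc group, then reductive amination. The iminium forms on the new CH2 carbon, so the stereocentre is not involved, and NaBH(OAc)3 does not reduce the chromone. The step is run while O7 is still benzylated so that formaldehyde meets no free phenol ring.

Step 14
Reactants: 23 (S)-7-(benzyloxy)-5-methoxy-6-(1-methylpiperidin-2-yl)-2-phenyl-4H-chromen-4-one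
Product: 24 (S)-7-hydroxy-5-methoxy-6-(1-methylpiperidin-2-yl)-2-phenyl-4H-chromen-4-one
Conditions: H2 (1 atm), 10% Pd/C, EtOAc–MeOH, rt, stopped at full conversion
Reagents that add atoms: none
Why: hydrogenolysis of the aryl benzyl ether, which is faster than reduction of the chromone C2=C3 bond or cleavage of the hindered benzylic C–N bond at ambient pressure. Room temperature and neutral work-up avoid quinone-methide racemisation of the product.

## Compound list

1 | 3,5-bis(benzyloxy)phenol | Oc1cc(OCc2ccccc2)cc(OCc2ccccc2)c1 | starting material
2 | [3,5-bis(benzyloxy)phenoxy]tri(propan-2-yl)silane | CC(C)[Si](Oc1cc(OCc2ccccc2)cc(OCc2ccccc2)c1)(C(C)C)C(C)C | intermediate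
3 | tert-butyl 2-oxopiperidine-1-carboxylate | O=C1CCCCN1C(=O)OC(C)(C)C | starting material
4 | {2,6-bis(benzyloxy)-4-[tri(propan-2-yl)silyloxy]phenyl}lithium | [Li]c1c(OCc2ccccc2)cc(O[Si](C(C)C)(C(C)C)C(C)C)cc1OCc1ccccc1 | intermediate (not isolated)
5 | tert-butyl (5-{2,6-bis(benzyloxy)-4-[tri(propan-2-yl)silyloxy]phenyl}-5-oxopentyl)carbamate | CC(C)(C)OC(=O)NCCCCC(=O)c1c(OCc2ccccc2)cc(O[Si](C(C)C)(C(C)C)C(C)C)cc1OCc1ccccc1 | intermediate
6 | 5-amino-1-{2,6-bis(benzyloxy)-4-[tri(propan-2-yl)silyloxy]phenyl}pentan-1-one | NCCCCC(=O)c1c(OCc2ccccc2)cc(O[Si](C(C)C)(C(C)C)C(C)C)cc1OCc1ccccc1 | intermediate (not isolated)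
7 | 6-{2,6-bis(benzyloxy)-4-[tri(propan-2-yl)silyloxy]phenyl}-2,3,4,5-tetrahydropyridine | CC(C)[Si](Oc1cc(OCc2ccccc2)c(C2=NCCCC2)c(OCc2ccccc2)c1)(C(C)C)C(C)C | intermediate
8 | (S)-2-{2,6-bis(benzyloxy)-4-[tri(propan-2-yl)silyloxy]phenyl}piperidine | CC(C)[Si](Oc1cc(OCc2ccccc2)c([C@@H]2CCCCN2)c(OCc2ccccc2)c1)(C(C)C)C(C)C | intermediate
9 | tert-butyl (S)-2-{2,6-bis(benzyloxy)-4-[tri(propan-2-yl)silyloxy]phenyl}piperidine-1-carboxylate | CC(C)[Si](Oc1cc(OCc2ccccc2)c([C@@H]2CCCCN2C(=O)OC(C)(C)C)c(OCc2ccccc2)c1)(C(C)C)C(C)C | intermediate
10 | tert-butyl (S)-2-[2,6-bis(benzyloxy)-4-hydroxyphenyl]piperidine-1-carboxylate | Oc1cc(OCc2ccccc2)c([C@@H]2CCCCN2C(=O)OC(C)(C)C)c(OCc2ccccc2)c1 | intermediate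
11 | tert-butyl (S)-2-[2,6-bis(benzyloxy)-3-bromo-4-hydroxyphenyl]piperidine-1-carboxylate | Oc1cc(OCc2ccccc2)c([C@@H]2CCCCN2C(=O)OC(C)(C)C)c(OCc2ccccc2)c1Br | intermediate
12 | tert-butyl (S)-2-[2,6-bis(benzyloxy)-3-bromo-4-(trimethylsilyloxy)phenyl]piperidine-1-carboxylate | C[Si](C)(C)Oc1cc(OCc2ccccc2)c([C@@H]2CCCCN2C(=O)OC(C)(C)C)c(OCc2ccccc2)c1Br | intermediate (not isolated)
13 | lithium 3,5-bis(benzyloxy)-4-[(S)-1-(tert-butoxycarbonyl)piperidin-2-yl]-2-(trimethylsilyl)phenolate | [Li+].[O-]c1cc(OCc2ccccc2)c([C@@H]2CCCCN2C(=O)OC(C)(C)C)c(OCc2ccccc2)c1[Si](C)(C)C | intermediate (not isolated)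
14 | tert-butyl (S)-2-[2,6-bis(benzyloxy)-3-(trimethylsilyl)-4-(trifluoromethylsulfonyloxy)phenyl]piperidine-1-carboxylate | C[Si](C)(C)c1c(OS(=O)(=O)C(F)(F)F)cc(OCc2ccccc2)c([C@@H]2CCCCN2C(=O)OC(C)(C)C)c1OCc1ccccc1 | intermediate
15 | 3-phenylprop-2-ynoic acid | OC(=O)C#Cc1ccccc1 | starting material
16 | tert-butyl (S)-2-[2,6-bis(benzyloxy)-3,4-didehydrophenyl]piperidine-1-carboxylate (aryne) | C1(=C(OCc2ccccc2)C#CC=C1OCc1ccccc1)[C@@H]1CCCCN1C(=O)OC(C)(C)C | intermediate (not isolated)
17 | tert-butyl (S)-2-[2,6-bis(benzyloxy)-4-hydroxy-3-(3-phenylprop-2-ynoyl)phenyl]piperidine-1-carboxylate | O=C(C#Cc1ccccc1)c1c(O)cc(OCc2ccccc2)c([C@@H]2CCCCN2C(=O)OC(C)(C)C)c1OCc1ccccc1 | intermediate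
18 | tert-butyl (S)-2-{2,6-bis(benzyloxy)-3-[(E)-3-(diethylamino)-3-phenylprop-2-enoyl]-4-hydroxyphenyl}piperidine-1-carboxylate | CCN(CC)/C(c1ccccc1)=C/C(=O)c1c(O)cc(OCc2ccccc2)c([C@@H]2CCCCN2C(=O)OC(C)(C)C)c1OCc1ccccc1 | intermediate (not isolated)
19 | tert-butyl (S)-2-[5,7-bis(benzyloxy)-4-oxo-2-phenyl-4H-chromen-6-yl]piperidine-1-carboxylate | O=c1cc(-c2ccccc2)oc2cc(OCc3ccccc3)c([C@@H]3CCCCN3C(=O)OC(C)(C)C)c(OCc3ccccc3)c12 | intermediate
20 | tert-butyl (S)-2-[7-(benzyloxy)-5-hydroxy-4-oxo-2-phenyl-4H-chromen-6-yl]piperidine-1-carboxylate | O=c1cc(-c2ccccc2)oc2cc(OCc3ccccc3)c([C@@H]3CCCCN3C(=O)OC(C)(C)C)c(O)c12 | intermediate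
21 | tert-butyl (S)-2-[7-(benzyloxy)-5-methoxy-4-oxo-2-phenyl-4H-chromen-6-yl]piperidine-1-carboxylate | COc1c([C@@H]2CCCCN2C(=O)OC(C)(C)C)c(OCc2ccccc2)cc2oc(-c3ccccc3)cc(=O)c12 | intermediate
22 | (S)-7-(benzyloxy)-5-methoxy-2-phenyl-6-(piperidin-2-yl)-4H-chromen-4-one | COc1c([C@@H]2CCCCN2)c(OCc2ccccc2)cc2oc(-c3ccccc3)cc(=O)c12 | intermediate (not isolated)
23 | (S)-7-(benzyloxy)-5-methoxy-6-(1-methylpiperidin-2-yl)-2-phenyl-4H-chromen-4-one | COc1c([C@@H]2CCCCN2C)c(OCc2ccccc2)cc2oc(-c3ccccc3)cc(=O)c12 | intermediate
24 | (S)-7-hydroxy-5-methoxy-6-(1-methylpiperidin-2-yl)-2-phenyl-4H-chromen-4-one | COc1c([C@@H]2CCCCN2C)c(O)cc2oc(-c3ccccc3)cc(=O)c12 | target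

## Step count and least certain steps

Total: 14 steps. Longest linear sequence: 14 steps (from 1; compounds 3 and 15 are bought).

**Step 9 (key step).**
- What may go wrong: the aryl anion may be protonated before it reaches the ester carbonyl, which gives simple O-arylation of the acid. It may instead close onto the alkyne carbon in a six-membered mode. The product phenoxide may be arylated by a second aryne. The propiolate may lose CO2 at the reaction temperature. All of these divert material from the C–O insertion.
- Fallback (no aryne): it sets out from 10. Iodination with N-iodosuccinimide in CH2Cl2 at low temperature should give tert-butyl (S)-2-[2,6-bis(benzyloxy)-4-hydroxy-3-iodophenyl]piperidine-1-carboxylate F1. Carbonylative Sonogashira coupling of F1 with phenylacetylene under CO with PdCl2(PPh3)2 and Et2NH in DMF at 60–100 °C should form the same ortho-hydroxyaryl ynone, which the amine cyclises in the same flask. The route is rejoined at 19.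

**Step 4.**
- What may go wrong: poor facial selectivity or slow turnover, because the C=N bond is shielded by two ortho benzyloxy groups and twisted out of conjugation with the aryl ring.
- Fallback (auxiliary control instead of catalyst control): it sets out from 2.
  - Lithiation as in step 2 and quenching with DMF should give 2,6-bis(benzyloxy)-4-[tri(propan-2-yl)silyloxy]benzaldehyde F2.
  - Condensation with (R)-2-methylpropane-2-sulfinamide and Ti(OEt)4 should give (R,E)-N-{2,6-bis(benzyloxy)-4-[tri(propan-2-yl)silyloxy]benzylidene}-2-methylpropane-2-sulfinamide F3.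
  - Addition of ClCH2CH2CH2CH2MgBr in CH2Cl2 at −48 °C, through the magnesium-chelated chair that exposes the Si face, should give (R)-N-[(S)-1-{2,6-bis(benzyloxy)-4-[tri(propan-2-yl)silyloxy]phenyl}-5-chloropentyl]-2-methylpropane-2-sulfinamide F4.
  - Ring closure with KN(SiMe3)2 in THF should give (S)-2-{2,6-bis(benzyloxy)-4-[tri(propan-2-yl)silyloxy]phenyl}-1-[(R)-tert-butylsulfinyl]piperidine F5.
  - HCl in MeOH at 0 °C removes the sulfinyl group, and the route is rejoined at 8.

**Step 11.**
- What may go wrong: loss of the Boc group under the Lewis acid, or incomplete cleavage at the hindered O5.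
- Fallback (differentiation by acidity instead of chelation): it sets out from 19. Hydrogenolysis of both benzyl ethers (H2, Pd/C, EtOAc–MeOH) should give tert-butyl (S)-2-(5,7-dihydroxy-4-oxo-2-phenyl-4H-chromen-6-yl)piperidine-1-carboxylate F6. The more acidic, non-chelated 7-hydroxyl is then benzylated selectively with one equivalent of benzyl bromide and K2CO3 in acetone at rt. The route is rejoined at 20.

**Step 14.**
- What may go wrong: over-reduction of the pyranone C2=C3 bond, slow hydrogenolysis because the tertiary amine binds the metal surface, or hydrogenolytic opening of the benzylic C–N bond.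
- Fallback (acidolytic instead of reductive cleavage): it sets out from 23. Treatment with CF3CO2H and pentamethylbenzene at rt transfers the benzyl cation to the arene scavenger. No new compound is made on this path (F0), and it arrives directly at 24 after neutralisation.

## Further compounds

F1 | step 9 | tert-butyl (S)-2-[2,6-bis(benzyloxy)-4-hydroxy-3-iodophenyl]piperidine-1-carboxylate | Oc1cc(OCc2ccccc2)c([C@@H]2CCCCN2C(=O)OC(C)(C)C)c(OCc2ccccc2)c1I
F2 | step 4 | 2,6-bis(benzyloxy)-4-[tri(propan-2-yl)silyloxy]benzaldehyde | O=Cc1c(OCc2ccccc2)cc(O[Si](C(C)C)(C(C)C)C(C)C)cc1OCc1ccccc1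
F3 | step 4 | (R,E)-N-{2,6-bis(benzyloxy)-4-[tri(propan-2-yl)silyloxy]benzylidene}-2-methylpropane-2-sulfinamide | CC(C)(C)[S@@](=O)/N=C/c1c(OCc2ccccc2)cc(O[Si](C(C)C)(C(C)C)C(C)C)cc1OCc1ccccc1
F4 | step 4 | (R)-N-[(S)-1-{2,6-bis(benzyloxy)-4-[tri(propan-2-yl)silyloxy]phenyl}-5-chloropentyl]-2-methylpropane-2-sulfinamide | CC(C)(C)[S@@](=O)N[C@@H](CCCCCl)c1c(OCc2ccccc2)cc(O[Si](C(C)C)(C(C)C)C(C)C)cc1OCc1ccccc1
F5 | step 4 | (S)-2-{2,6-bis(benzyloxy)-4-[tri(propan-2-yl)silyloxy]phenyl}-1-[(R)-tert-butylsulfinyl]piperidine | CC(C)(C)[S@@](=O)N1CCCC[C@H]1c1c(OCc2ccccc2)cc(O[Si](C(C)C)(C(C)C)C(C)C)cc1OCc1ccccc1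
F6 | step 11 | tert-butyl (S)-2-(5,7-dihydroxy-4-oxo-2-phenyl-4H-chromen-6-yl)piperidine-1-carboxylate | O=c1cc(-c2ccccc2)oc2cc(O)c([C@@H]3CCCCN3C(=O)OC(C)(C)C)c(O)c12
F0 | step 14 | none | none
A1 | alternative 1 | tert-butyl (S)-2-(7-hydroxy-5-methoxy-4-oxo-2-phenyl-4H-chromen-6-yl)piperidine-1-carboxylate | COc1c([C@@H]2CCCCN2C(=O)OC(C)(C)C)c(O)cc2oc(-c3ccccc3)cc(=O)c12
A2 | alternative 1 | tert-butyl [5-hydroxy-5-(7-hydroxy-5-methoxy-4-oxo-2-phenyl-4H-chromen-6-yl)pentyl]carbamate (racemic) | COc1c(C(O)CCCCNC(=O)OC(C)(C)C)c(O)cc2oc(-c3ccccc3)cc(=O)c12
A3 | alternative 1 | tert-butyl [5-(5-methoxy-4,7-dioxo-2-phenyl-4H-chromen-6(7H)-ylidene)pentyl]carbamate (ortho-quinone methide) | COC1=C2C(=O)C=C(c3ccccc3)OC2=CC(=O)C1=CCCCCNC(=O)OC(C)(C)C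
A4 | alternative 2 | 7-hydroxy-5-methoxy-2-phenyl-6-(pyridin-2-yl)-4H-chromen-4-one | COc1c(-c2ccccn2)c(O)cc2oc(-c3ccccc3)cc(=O)c12
A5 | alternative 2 | 5-methoxy-2-phenyl-6,7-didehydro-4H-chromen-4-one (aryne) | COC1=C2C(=O)C=C(c3ccccc3)OC2=CC#C1
A6 | alternative 2 | pyridine N-oxide | [O-][n+]1ccccc1
A7 | alternative 3 | tert-butyl (S)-2-{5-hydroxy-4-oxo-2-phenyl-7-[tri(propan-2-yl)silyloxy]-4H-chromen-6-yl}piperidine-1-carboxylate | Oc1c([C@@H]2CCCCN2C(=O)OC(C)(C)C)c(O[Si](C(C)C)(C(C)C)C(C)C)cc2oc(-c3ccccc3)cc(=O)c12
A8 | alternative 3 | 2-(2-diazoacetyl)-6-phenyl-4H-pyran-4-one | [N-]=[N+]=CC(=O)c1cc(=O)cc(-c2ccccc2)o1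
A9 | alternative 3 | tert-butyl (S)-2-{[tri(propan-2-yl)silyloxy]ethynyl}piperidine-1-carboxylate | CC(C)[Si](OC#C[C@@H]1CCCCN1C(=O)OC(C)(C)C)(C(C)C)C(C)C
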